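**Strategy.** The azepane ring (N4, C5–C9, C9a) is read as a cyclohexanone C5–C6–C7–C8–C9–C9a into which N4 has been inserted, and the tetrahydrofuran carbons C8–C11 as a cyclobutenone. One domino operation joins an achiral azido 2-silyloxydiene and cyclobut-2-enone: an enantioselective endo Diels–Alder reaction forms C7–C8 and C9–C9a, and an intramolecular azido-Schmidt ring expansion then forms N4–C9a and N4–C5, closing azepinone and pyrrolidine and fixing C8, C9 and C9a. Baeyer–Villiger oxidation, Mitsunobu inversion at C8, ethylation, spirolactone annulation, anodic oxidation with a vinylogous Mannich reaction at C3, hydrogenation and lactam reduction finish the target.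

Key step: step 5

Remark on numbering and assumptions: atoms carry the target's numbering throughout: pyrrolidine C1–C3, N4, azepane C5–C9, ring fusion C9a, C10 (ethyl-bearing), C11 (spiro), C12–C14 (spirolactone CH2, CHMe, C=O), C18–C21 (side-chain lactone CH–O, CH2, CHMe, C=O). Compounds 1, 5, 13 and 18 are taken as commercial. The facial sense of the oxazaborolidinium catalyst with cyclobutenone is assumed to follow the model for 2-cycloalkenones; if it proves opposite, the catalyst antipode is used.

**Step 1**
Reactants: 1 5-azidopentanoic acid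
Product: 2 5-azido-N-methoxy-N-methylpentanamide
Conditions: CDI, CH2Cl2, rt; then MeNHOMe·HCl
Reagents that add atoms: N,O-dimethylhydroxylamine hydrochloride, CNOC.Cl
Why: The acyl imidazolide formed with CDI is intercepted by N,O-dimethylhydroxylamine (Weinreb amide formation), and the alkyl azide is inert under these conditions.

**Step 2**
Reactants: 2 5-azido-N-methoxy-N-methylpentanamide
Product: 3 7-azidohept-1-en-3-one
Conditions: CH2=CHMgBr (1.2 equiv), THF, −78 → 0 °C; inverse quench into cold 2 M HCl
Reagents that add atoms: vinylmagnesium bromide, C=C[Mg]Br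
Why: Weinreb ketone synthesis: the magnesium-chelated tetrahedral adduct survives until the acidic quench, so one vinyl group is delivered, and the acid quench keeps the liberated amine from adding to the enone.

**Step 3**
Reactants: 3 7-azidohept-1-en-3-one
Product: 4 tert-butyl{[(3Z)-7-azidohepta-1,3-dien-3-yl]oxy}dimethylsilane
Conditions: TBSOTf, Et3N, Et2O, −78 → 0 °C
Reagents that add atoms: tert-butyldimethylsilyl triflate, CC(C)(C)[Si](C)(C)OS(=O)(=O)C(F)(F)F
Why: Soft enolisation on the only enolisable side (C9a–H) with silyl triflate and amine gives the cross-conjugated 2-silyloxydiene, the chain preferring the Z position anti to the vinyl group.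

**Step 4**
Reactants: 5 3-bromocyclobutan-1-one
Product: 6 cyclobut-2-en-1-one
Conditions: n-Bu3N, CH2Cl2, rt; vacuum transfer, kept as a cold CH2Cl2 solution
Reagents that add atoms: none
Why: E1cB dehydrobromination of the β-bromo ketone by the amine base gives the strained enone, which is used at once.

**Step 5**
Reactants: 4 tert-butyl{[(3Z)-7-azidohepta-1,3-dien-3-yl]oxy}dimethylsilane, 6 cyclobut-2-en-1-one
Product: 9 (8S,9S,9aS)-keto-lactam: hexahydropyrrolo[1,2-a]azepin-5-one with a cyclobutanone fused cis across C8–C9 (C11=O on C8, C10H2 on C9), H8, H9 and H9a all cis, via Diels–Alder adduct 7 (not isolated), via azido diketone 8 (not isolated)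
Conditions: (S)-1-(2-methylphenyl)-3,3-diphenyltetrahydro-1H,3H-pyrrolo[1,2-c][1,3,2]oxazaborole (20 mol%), HNTf2 (20 mol%), CH2Cl2, −78 °C; then TfOH (2 equiv), −78 → 0 °C; aq. NaHCO3
Reagents that add atoms: none
Why: The chiral oxazaborolidinium ion binds cyclobutenone 6 and the (Z)-2-silyloxydiene 4 adds by an endo [4+2] cycloaddition (C7–C8 and C9–C9a bonds, the silyloxy-activated terminus C9a going to the β-carbon C9) to give the cis-bicyclo[4.2.0]octene 7; TfOH then C-protonates the enol ether, the tethered azide adds to the activated C5 carbonyl through a six-membered azidohydrin, and C9a migrates from C5 to N4 with loss of N2 (intramolecular azido-Schmidt reaction; N4–C5 and N4–C9a bonds). The closest known reaction type is the acid-promoted domino Diels–Alder/azido-Schmidt reaction of azido silyloxydienes with enones, joined to the oxazaborolidinium-catalysed enantioselective Diels–Alder reaction of 2-cycloalkenones. The cyclohexene closes by intermolecular [4+2] cycloaddition, the azepinone by one-atom ring expansion (1,2-shift of C9a to nitrogen), and the pyrrolidine as the consequence of that shift, formally a 5-exo closure on N4. C8 and C9 are cis because the dienophile is a ring, C9a is cis to both through the endo transition state with the outside Z substituent, the absolute sense comes from the catalyst, and C9a migrates with retention. The step needs para regioselectivity (2-silyloxy control), endo and enantiofacial selectivity (catalyst; only the Z-diene reacts), fused rather than bridged lactam (the antiperiplanar ring-fusion bond C5–C9a migrates), and azide attack at C5 rather than at the cyclobutanone (six- against eight-membered azidohydrin).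

**Step 6**
Reactants: 9 (8S,9S,9aS)-keto-lactam
Product: 10 [(8S,9R,9aS)-8-hydroxy-5-oxooctahydro-1H-pyrrolo[1,2-a]azepin-9-yl]acetic acid (OH and CH2CO2H cis)
Conditions: 30% H2O2, NaOH, MeOH/H2O, 0 °C; then HCl to pH 4 at 0 °C, extraction, used at once
Reagents that add atoms: hydrogen peroxide, OO; sodium hydroxide, [Na+].[OH-]
Why: Baeyer–Villiger oxidation with alkaline peroxide: hydroperoxide adds to the strained cyclobutanone, the more substituted carbon C8 migrates to oxygen with retention, and hydroxide opens the lactone, so the cis hydroxy acid is obtained after careful acidification.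

**Step 7**
Reactants: 10 cis hydroxy acid
Product: 11 (8R,9R,9aS)-trans-fused γ-lactone lactam (ring O on C8, C10H2 on C9, C11=O; C5 lactam)
Conditions: PPh3, DIAD, THF, 0 °C → rt, high dilution
Reagents that add atoms: none
Why: Mitsunobu lactonisation: the C8 alcohol becomes an oxyphosphonium leaving group and the tethered carboxylate displaces it in a 5-exo-tet SN2 step with inversion, which gives the trans-fused lactone with (8R) configuration.

**Step 8**
Reactants: 11 (8R,9R,9aS)-trans-lactone lactam
Product: 12 (8R,9R,9aS,10S)-10-ethyl trans-lactone lactam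
Conditions: LiN(SiMe3)2, THF, −78 °C; EtI, DMPU, −78 → −30 °C
Reagents that add atoms: iodoethane, CCI
Why: Lactone enolate alkylation (the lactone α-CH2 is more acidic than the lactam α-CH2): iodoethane approaches the enolate face opposite to the C9–C9a bond, which sets C10 with the ethyl group trans to C9a.

**Step 9**
Reactants: 12 (8R,9R,9aS,10S)-10-ethyl trans-lactone lactam, 13 (R)-3-bromo-2-methylpropan-1-ol
Product: 15 lactol: (8R,9R,9aS,10S)-11-hydroxy-11-[(2S)-3-hydroxy-2-methylpropyl] hemiketal of the lactone (C11 anomers), via dilithio reagent 14 (not isolated)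
Conditions: 13, n-BuLi (1 equiv) then t-BuLi (2 equiv), Et2O, −78 °C; then 12, THF, −78 °C; H2O
Reagents that add atoms: none
Why: Deprotonation and bromine–lithium exchange give the γ-lithio alkoxide, whose 1,2-addition to the lactone carbonyl (faster than to the tertiary lactam at −78 °C) stops at the lactolate; C13 comes unchanged from 13.

**Step 10**
Reactants: 15 lactol
Product: 16 (8R,9R,9aS,10S,11S,13S)-spirolactone lactam (the target skeleton lacking the C3 side chain, with C5=O)
Conditions: TEMPO (20 mol%), PhI(OAc)2, CH2Cl2/pH 7 buffer, rt; then CSA (cat.), CH2Cl2, rt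
Reagents that add atoms: none
Why: Oxoammonium (TEMPO) oxidation turns the primary alcohol into an aldehyde that the C11 hemiketal hydroxyl traps as a spiro lactol, which is oxidised on to the lactone; acid equilibration through the C11 oxocarbenium ion should favour the spiro isomer with the lactone oxygen syn and the C12 methylene anti to the C10 ethyl group (thermodynamic control of C11).

**Step 11**
Reactants: 16 spirolactone lactam
Product: 17 3-methoxy derivative of 16 (N,O-acetal, both C3 epimers)
Conditions: MeOH, Et4NOTs, graphite anode and cathode, undivided cell, constant current (about 2.5 F/mol), 0 °C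
Reagents that add atoms: methanol, CO
Why: Shono oxidation: anodic two-electron oxidation of the N-acyl amine and capture by methanol, which takes place at the less substituted α-carbon C3 rather than at the tertiary C9a.

**Step 12**
Reactants: 18 3-methylfuran-2(5H)-one
Product: 19 trimethyl[(3-methylfuran-2-yl)oxy]silane
Conditions: TMSOTf, Et3N, CH2Cl2, 0 °C
Reagents that add atoms: trimethylsilyl triflate, C[Si](C)(C)OS(=O)(=O)C(F)(F)F
Why: O-silylation of the butenolide dienolate gives the aromatic 2-silyloxyfuran (silyl dienol ether formation).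

**Step 13**
Reactants: 17 3-methoxy lactam, 19 trimethyl[(3-methylfuran-2-yl)oxy]silane
Product: 20 (3S,8R,9R,9aS,10S,11S,13S,18S)-butenolide lactam (C3 bears the 4-methyl-5-oxo-2,5-dihydrofuran-2-yl group)
Conditions: TMSOTf (10 mol%), CH2Cl2, −78 °C
Reagents that add atoms: none
Why: Vinylogous Mannich reaction: the silyl triflate ionises the N,O-acetal to the N-acyliminium ion and the silyloxyfuran adds through its C5 to the face of C3 anti to C9 (3,9a-trans), with the threo preference usual for cyclic N-acyliminium ions setting (18S).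

**Step 14**
Reactants: 20 butenolide lactam
Product: 21 (3S,8R,9R,9aS,10S,11S,13S,18S,20S)-5-oxo derivative of the target (lactam)
Conditions: H2 (4 atm), Rh/Al2O3, EtOAc, rt
Reagents that add atoms: none
Why: Heterogeneous hydrogenation of the butenolide from the face opposite to the C18 substituent places the methyl group cis to it, which sets (20S).

**Step 15**
Reactants: 21 5-oxo derivative of the target
Product: 22 target, (3S,8R,9R,9aS,10S,11S,13S,18S,20S)
Conditions: Zn(OAc)2 (10 mol%), (EtO)3SiH (3 equiv), THF, 40 °C
Reagents that add atoms: none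
Why: Zinc-catalysed hydrosilylation reduces the tertiary lactam to the amine through the O-silyl hemiaminal and iminium ion, while the two lactones and the spiroketal should be left untouched.

**Compound list**

1 | 5-azidopentanoic acid | OC(=O)CCCCN=[N+]=[N-] | starting material
2 | 5-azido-N-methoxy-N-methylpentanamide | CON(C)C(=O)CCCCN=[N+]=[N-] | intermediate
3 | 7-azidohept-1-en-3-one | C=CC(=O)CCCCN=[N+]=[N-] | intermediate
4 | tert-butyl{[(3Z)-7-azidohepta-1,3-dien-3-yl]oxy}dimethylsilane | [N-]=[N+]=NCCC/C=C(\O[Si](C)(C)C(C)(C)C)C=C | intermediate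
5 | 3-bromocyclobutan-1-one | O=C1CC(Br)C1 | starting material
6 | cyclobut-2-en-1-one | O=C1C=CC1 | intermediate
7 | Diels–Alder adduct, all-cis 2-(3-azidopropyl)-3-(tert-butyldimethylsilyloxy)bicyclo[4.2.0]oct-3-en-7-one | O=C1C[C@H]2[C@@H]1CC=C(O[Si](C)(C)C(C)(C)C)[C@H]2CCCN=[N+]=[N-] | intermediate
8 | azido diketone, all-cis 2-(3-azidopropyl)bicyclo[4.2.0]octane-3,7-dione | O=C1C[C@H]2[C@@H]1CCC(=O)[C@H]2CCCN=[N+]=[N-] | intermediate
9 | (8S,9S,9aS)-keto-lactam, cyclobutanone cis-fused across C8–C9 of hexahydropyrrolo[1,2-a]azepin-5-one | O=C1C[C@H]2[C@@H]1CCC(=O)N3[C@H]2CCC3 | intermediate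
10 | [(8S,9R,9aS)-8-hydroxy-5-oxooctahydro-1H-pyrrolo[1,2-a]azepin-9-yl]acetic acid | OC(=O)C[C@H]1[C@H](CCC(=O)N2[C@H]1CCC2)O | intermediate
11 | (8R,9R,9aS)-trans-fused γ-lactone lactam | O=C1C[C@H]2[C@@H](CCC(=O)N3[C@H]2CCC3)O1 | intermediate
12 | (8R,9R,9aS,10S)-10-ethyl trans-lactone lactam | CC[C@H]1[C@H]2[C@@H](CCC(=O)N3[C@H]2CCC3)OC1=O | intermediate
13 | (R)-3-bromo-2-methylpropan-1-ol | BrC[C@H](C)CO | starting material
14 | lithium (2S)-3-lithio-2-methylpropan-1-olate | [Li]C[C@H](C)CO[Li] | intermediate
15 | lactol, (8R,9R,9aS,10S)-11-hydroxy-11-[(2S)-3-hydroxy-2-methylpropyl] hemiketal (C11 anomers) | CC[C@H]1[C@H]2[C@@H](CCC(=O)N3[C@H]2CCC3)OC1(O)C[C@H](C)CO | intermediate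
16 | (8R,9R,9aS,10S,11S,13S)-spirolactone lactam | CC[C@H]1[C@H]2[C@@H](CCC(=O)N3[C@H]2CCC3)O[C@]12C[C@H](C)C(=O)O2 | intermediate
17 | 3-methoxy derivative of 16 (C3 epimers) | CC[C@H]1[C@H]2[C@@H](CCC(=O)N3[C@H]2CCC3OC)O[C@]12C[C@H](C)C(=O)O2 | intermediate
18 | 3-methylfuran-2(5H)-one | CC1=CCOC1=O | starting material
19 | trimethyl[(3-methylfuran-2-yl)oxy]silane | Cc1ccoc1O[Si](C)(C)C | intermediate
20 | (3S,8R,9R,9aS,10S,11S,13S,18S)-butenolide lactam | CC[C@H]1[C@H]2[C@@H](CCC(=O)N3[C@H]2CC[C@H]3[C@@H]2C=C(C)C(=O)O2)O[C@]12C[C@H](C)C(=O)O2 | intermediate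
21 | (3S,8R,9R,9aS,10S,11S,13S,18S,20S)-5-oxo derivative of the target | CC[C@H]1[C@H]2[C@@H](CCC(=O)N3[C@H]2CC[C@H]3[C@@H]2C[C@H](C)C(=O)O2)O[C@]12C[C@H](C)C(=O)O2 | intermediate
22 | target, (3S,8R,9R,9aS,10S,11S,13S,18S,20S) | CC[C@H]1[C@H]2[C@@H](CCCN3[C@H]2CC[C@H]3[C@@H]2C[C@H](C)C(=O)O2)O[C@]12C[C@H](C)C(=O)O2 | target

**Total step count:** 15
**Longest linear sequence:** 13 steps (steps 1–3, 5–11, 13–15)

**Steps most likely to fail**

Step 5. The small, very reactive enone may react through an uncatalysed background cycloaddition or be poorly discriminated by the chiral Lewis acid, which would lower the enantiomeric purity; silyl transfer (Mukaiyama–Michael addition) instead of cycloaddition is a second hazard. The fallback replaces asymmetric catalysis by classical resolution. It sets out from 4 and 6: an uncatalysed cycloaddition (CH2Cl2, 0 °C → rt) followed by TfOH should give the racemic keto-lactam, that is 9 together with its enantiomer ent-9 F1. Alkaline H2O2 as in step 6 then gives the racemic hydroxy acid, 10 together with ent-10 F2. Crystallisation with 1-phenylethylamine (as a single enantiomer, whichever gives the less soluble salt of 10) should give the 1-phenylethylammonium salt of 10 F3, and acidification to pH 4 returns the route at 10.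

Step 13. The silyl triflate may ionise the spiro ketal-ester at C11 as well as the N,O-acetal, and the threo preference at C18 may be eroded. The fallback builds the lactone stepwise and sets out from 17. Potassium vinyltrifluoroborate (CH2=CHBF3K) with BF3·OEt2 in CH2Cl2 should add a vinyl group anti to C9 to give the 3-vinyl lactam F8. Ozonolysis (O3, CH2Cl2, −78 °C; Me2S) gives the 3-formyl lactam F9. Barbier allylation–lactonisation with ethyl 2-(bromomethyl)acrylate and Zn in THF/aq. NH4Cl, with chelation between lactam carbonyl and aldehyde expected to direct the (18S) adduct, gives the α-methylene lactone F10. Hydrogenation (H2, Pd/C) from the face opposite to C18 returns the route at 21.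

Step 7. The hydroxy acid may relactonise with retention before activation, or lactonise through an acyloxyphosphonium ion, which would return the cis lactone. The fallback inverts C8 intermolecularly and sets out from 10. TsOH (cat.) closes it to the cis-lactone F4, and neat pyrrolidine opens this to the hydroxy pyrrolidine amide F5. Intermolecular Mitsunobu reaction with 4-nitrobenzoic acid (PPh3, DIAD) gives the C8-inverted 4-nitrobenzoate F6, and K2CO3/MeOH frees the trans hydroxy amide F7. TsOH in hot toluene lactonises this with retention at C8 and loss of pyrrolidine, returning the route at 11.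

**Further compounds**

F1 | step 5 | ent-9, enantiomer of keto-lactam 9 (formed with 9 as the racemate) | O=C1C[C@@H]2[C@H]1CCC(=O)N3[C@@H]2CCC3
F2 | step 5 | ent-10, enantiomer of hydroxy acid 10 (formed with 10 as the racemate) | OC(=O)C[C@@H]1[C@@H](CCC(=O)N2[C@@H]1CCC2)O
F3 | step 5 | 1-phenylethylammonium salt of 10 (hand of the amine not drawn) | [O-]C(=O)C[C@H]1[C@H](CCC(=O)N2[C@H]1CCC2)O.CC([NH3+])c1ccccc1
F4 | step 7 | (8S,9R,9aS)-cis-fused γ-lactone lactam | O=C1C[C@H]2[C@H](CCC(=O)N3[C@H]2CCC3)O1
F5 | step 7 | (8S,9R,9aS)-hydroxy pyrrolidine amide | O=C(N1CCCC1)C[C@H]1[C@H](CCC(=O)N2[C@H]1CCC2)O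
F6 | step 7 | (8R,9R,9aS)-4-nitrobenzoate of the pyrrolidine amide | O=C(N1CCCC1)C[C@H]1[C@@H](CCC(=O)N2[C@H]1CCC2)OC(=O)c1ccc(cc1)[N+](=O)[O-]
F7 | step 7 | (8R,9R,9aS)-hydroxy pyrrolidine amide | O=C(N1CCCC1)C[C@H]1[C@@H](CCC(=O)N2[C@H]1CCC2)O
F8 | step 13 | (3S)-3-vinyl spirolactone lactam | CC[C@H]1[C@H]2[C@@H](CCC(=O)N3[C@H]2CC[C@H]3C=C)O[C@]12C[C@H](C)C(=O)O2
F9 | step 13 | (3S)-3-formyl spirolactone lactam | CC[C@H]1[C@H]2[C@@H](CCC(=O)N3[C@H]2CC[C@H]3C=O)O[C@]12C[C@H](C)C(=O)O2
F10 | step 13 | (3S,18S)-α-methylene lactone lactam | CC[C@H]1[C@H]2[C@@H](CCC(=O)N3[C@H]2CC[C@H]3[C@@H]2CC(=C)C(=O)O2)O[C@]12C[C@H](C)C(=O)O2
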